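## The problem

1. Target 26 is an eleven-membered carbocycle (ring atoms C1–C11). Three rigid units are separated by single sp3 atoms only: a cis olefin C2=C3 attached directly to the quaternary stereocentre C1 (methyl, 4-methylpent-3-enyl), a trisubstituted oxirane C5–C6 with C4 and C7 trans on the three-membered ring, and a cis enone C8(=O)–C9(CH2OH)=C10.
2. Five- to seven-membered carbocyclic precursors cannot hold C5–C6 with this trans geometry, so ring-expansion and fragmentation routes lose the oxirane stereochemistry. The ring therefore has to be closed from an open chain against transannular strain.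
3. C1 is insulated by trigonal carbons on both sides. It can neither control nor be controlled by the other stereocentres and needs absolute control of its own.
4. C4–C7 are contiguous. The oxirane oxygen is syn (threo) to the C7 hydroxyl, which is what C7–OH-directed peracid epoxidation of the E olefin gives under 1,3-allylic strain control. It is also syn to the C4 oxygen, which C4–OH direction is not expected to deliver. C4 and C7 therefore each need an independent source of chirality, and only C7 can be used to set C5/C6.
5. The functional groups are fragile: a 2,3-epoxy alcohol (Payne rearrangement, opening), an α-ketol next to the oxirane (epimerisation, β-elimination on enolisation), a cis enone (isomerisation, conjugate addition) and an allylic senecioate (acyl migration, deconjugation). The end game must be short and close to neutral.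
6. The feature that makes the key step possible: C1 carries a cis-alkenyl group (C2=C3) and lies β to the trigonal carbon C10 across the C11 methylene. C10, C11, C1, its methyl and the 4-methylpent-3-enyl chain are the ten carbons of geranic acid, so a C1–B bond can be set by conjugate borylation of a geranate. A cis alkene on a fully substituted carbon is what a stereoretentive boron-to-carbon shift onto an E-alkenyl group followed by anti elimination produces.

## Retrosynthesis

**End game (26 ⇒ 25 ⇒ 24 ⇒ 23).** The cuts are the two O–Si bonds and the C4–O acyl bond. The ester must be introduced while O7 and O9' are masked, because three free hydroxyls could not be told apart. The silyl ethers come off last with buffered fluoride. Enone 23 already holds the ring and every stereocentre. The forward steps are PMB removal, acylation of a hindered secondary alcohol and desilylation.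

**Ring opening at C8–C9 (23 ⇒ 22 ⇒ 21).** The ring is opened between the ketone carbon and the alkene carbon: Nozaki–Hiyama–Kishi closure of iodo-aldehyde 21 to carbinol 22, then oxidation. This bond joins two unhindered trigonal carbons, and the carbinol stereocentre it creates is erased by oxidation. C4–C7 and both olefin geometries stay outside the ring-forming event. Closure at C3–C4 would put C4 under unknown macrocyclic control; closure at C1–C2 would make the most hindered bond in the entropically worst step. The forward reaction must insert into C–I selectively and tolerate oxirane, silyl ethers and PMB ether at high dilution.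

**Union at the quaternary carbon (21 ⇒ 20 ⇒ 17 + 7).** Aldehyde 21 comes from triethylsilyl ether 20. Compound 20 is cut at C1–C2 into alkenyl iodide 17 (C2–C8, all four oxygenated stereocentres) and tertiary boronic ester 7 (C1, C9–C11, both side chains). In the forward direction alkenyllithium 18 adds to 7 to give boronate 19; iodine then triggers the 1,2-shift and anti elimination. This forms C1–C2 with retention at C1 and delivers the Z olefin, and the same iodine converts the stannane into the C9 iodide. A cut at C3–C4 would leave the cis-alkenyl/quaternary linkage to linear chemistry and create C4 in the coupling. A [3,3] cut at C1–C11 gives the E olefin. The two fragments are of similar size, and neither contains a ring larger than three atoms.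

**Fragment A (7 ⇒ 6 ⇒ 5 ⇒ 4 ⇒ 3 ⇒ 2 ⇒ 1).** Stannane 7 is the silyl ether of 6, which arises from propargylic alcohol 5 by hydroxyl-directed trans-hydrostannation. This fixes the enone geometry before the ring exists. Alcohol 5 comes from aldehyde 3 by two one-carbon homologations through alkyne 4. Aldehyde 3 comes from ester 2, and 2 from methyl geranate 1 by enantioselective conjugate borylation. The C–B bond is the only stereocentre, and all ten carbons come from 1.

**Fragment B (17 ⇒ 16 ⇒ 15 ⇒ 14 ⇒ 13 ⇒ 12 ⇒ 10 ⇒ 9 ⇒ 8).** The oxirane of 16 (silylated to 17) is made from allylic alcohol 15 by hydroxyl-directed epoxidation. This is done in the fragment, where the only other alkene is the electron-poor iodoalkene; in the full molecule the 4-methylpent-3-enyl olefin would compete for a peracid. Alcohol 15 comes from acetonide 13 through diol 14. The iodoalkene of 13 comes from alkyne 12 by hydrozirconation. The C3–C4 bond and the C4 stereocentre come from ligand-controlled alkynylation of enal 9 (giving 10, then ether 12 through 11). The E olefin C5=C6 comes from a Wittig reaction on (R)-glyceraldehyde acetonide 8, which supplies C7.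

## Roads not taken

Alternative 1: The most obvious plan cuts C3–C4 last. A linear seco iodo-aldehyde A1 (Z-iodoalkene on the quaternary carbon, α,β-epoxy aldehyde at C4) would be closed by a Nozaki–Hiyama–Kishi reaction, or the ring would be closed by metathesis at C2=C3. The quaternary centre would come from a separate asymmetric alkylation and be carried through a long linear sequence. The chosen plan is better for three reasons. C4 would be created during ring closure under macrocyclic control, and addition to an α,β-epoxy aldehyde normally favours the anti (erythro) product, whereas 26 needs syn. The cis-alkenyl group would have to be built on a neopentyl aldehyde in extra steps. Nothing would be convergent. In the chosen route C4 is set by ligand control, and C1–C2 and the Z geometry are made in the union.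

Alternative 2: A transannular cut C3–C9 suggests ring expansion. Anionic oxy-Cope rearrangement of a 1,2-dialkenylcycloheptenol A2 would form C1–C11 and the quaternary centre and enlarge the ring by four atoms. The seven-membered ring of A2 must contain C5=C6 as a cis olefin, but the oxirane of 26 derives from the E olefin, so the C4–C7 stereochemistry cannot be carried through and needs an inversion sequence afterwards. A2 also has two adjacent fully substituted carbons and as many stereocentres as the product. The C3 oxygen would have to be removed again, and the tertiary alkoxide β to oxygenated carbons invites retro-aldol cleavage. The precursor is not simpler than the product.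

Alternative 3: A cut at C1–C11 by [3,3] rearrangement. Ireland–Claisen rearrangement of secondary allylic acetate A3 would transfer chirality from C3–O to C1 and give acid A4 with the quaternary centre. The chair transition state places the C4 chain equatorial, and with a trisubstituted alkene terminus the axial alternative is further disfavoured. The new C2=C3 double bond is therefore E, as in A4, whereas 26 needs Z. The C10 carboxyl would still need the same two homologations. The boron route gives Z through an anti elimination and fixes C1 by catalysis without a sacrificial carbinol.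

Key step: step 15

Remark on the chemistry: methyl geranate 1 is assumed to be geometrically pure 2E (E and Z esters would give opposite configurations at C1); locants C1–C11 follow the ring of 26 (C1 quaternary, C8 ketone, C9' hydroxymethyl carbon).

Step 1
Reactants: 1 methyl (2E)-3,7-dimethylocta-2,6-dienoate (methyl geranate)
Product: 2 methyl (3R)-3,7-dimethyl-3-(4,4,5,5-tetramethyl-1,3,2-dioxaborolan-2-yl)oct-6-enoate
Conditions: B2pin2, CuCl (cat.), NaOt-Bu (cat.), chiral Josiphos-type ferrocenyl bisphosphine (enantiomer that gives 3R), MeOH, THF, rt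
Reagents that add atoms: bis(pinacolato)diboron, CC1(C)OB(OC1(C)C)B1OC(C)(C)C(C)(C)O1
Why: Copper-catalysed enantioselective conjugate borylation of a β,β-disubstituted enoate; the chiral copper–boryl complex adds to one face of the E enoate and methanol protonates the copper enolate, which sets C1 as a tertiary C–B bond. The isolated trisubstituted olefin does not react with the copper–boryl species.

Step 2
Reactants: 2 methyl (3R)-3,7-dimethyl-3-(pinacolboryl)oct-6-enoate
Product: 3 (3R)-3,7-dimethyl-3-(4,4,5,5-tetramethyl-1,3,2-dioxaborolan-2-yl)oct-6-enal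
Conditions: i-Bu2AlH, CH2Cl2, −78 °C; aqueous potassium sodium tartrate
Reagents that add atoms: none
Why: Partial ester reduction stops at the aluminium hemiacetal at low temperature and gives the aldehyde on work-up; the hindered tertiary pinacol boronate should not react with the hydride.

Step 3
Reactants: 3 (3R)-3,7-dimethyl-3-(pinacolboryl)oct-6-enal
Product: 4 2-[(4R)-4,8-dimethylnon-7-en-1-yn-4-yl]-4,4,5,5-tetramethyl-1,3,2-dioxaborolane
Conditions: dimethyl (1-diazo-2-oxopropyl)phosphonate, K2CO3, MeOH, 0 °C to rt
Reagents that add atoms: dimethyl (1-diazo-2-oxopropyl)phosphonate, CC(=O)C(=[N+]=[N-])P(=O)(OC)OC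
Why: Ohira–Bestmann homologation converts the aldehyde carbon C10 into an alkyne carbon and adds C9 under mild carbonate conditions that a tertiary alkyl pinacol boronate tolerates.

Step 4
Reactants: 4 2-[(4R)-4,8-dimethylnon-7-en-1-yn-4-yl]pinacolborane
Product: 5 (5R)-5,9-dimethyl-5-(4,4,5,5-tetramethyl-1,3,2-dioxaborolan-2-yl)dec-8-en-2-yn-1-ol
Conditions: LDA, THF, −78 °C; paraformaldehyde, −78 °C to rt
Reagents that add atoms: formaldehyde (as paraformaldehyde), C=O
Why: Hydroxymethylation of the lithium acetylide adds C9'; a non-nucleophilic amide base is used because alkyllithium reagents would add to boron.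

Step 5
Reactants: 5 (5R)-5,9-dimethyl-5-(pinacolboryl)dec-8-en-2-yn-1-ol
Product: 6 (2Z,5R)-5,9-dimethyl-5-(4,4,5,5-tetramethyl-1,3,2-dioxaborolan-2-yl)-2-(tributylstannyl)deca-2,8-dien-1-ol
Conditions: Bu3SnH, [Cp*RuCl]4 (cat.; Cp* = C5Me5), CH2Cl2, rt
Reagents that add atoms: tributyltin hydride, CCCC[SnH](CCCC)CCCC
Why: Ruthenium-catalysed trans-hydrostannation of a propargylic alcohol; hydrogen bonding of the hydroxyl to the Ru–Cl unit steers tin to the proximal carbon C9, and trans addition places tin cis to C11. This is the geometry of the enone once C8 replaces tin.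

Step 6
Reactants: 6 (2Z,5R)-5,9-dimethyl-5-(pinacolboryl)-2-(tributylstannyl)deca-2,8-dien-1-ol
Product: 7 tert-butyl{[(2Z,5R)-5,9-dimethyl-5-(4,4,5,5-tetramethyl-1,3,2-dioxaborolan-2-yl)-2-(tributylstannyl)deca-2,8-dien-1-yl]oxy}dimethylsilane (fragment A)
Conditions: TBSCl, imidazole, CH2Cl2, 0 °C to rt
Reagents that add atoms: tert-butyldimethylsilyl chloride, CC(C)(C)[Si](C)(C)Cl
Why: Standard silylation of a primary alcohol; it removes the acidic proton before the organolithium step and gives the O9' protecting group that stays to the end.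

Step 7
Reactants: 8 (4R)-2,2-dimethyl-1,3-dioxolane-4-carbaldehyde ((R)-glyceraldehyde acetonide)
Product: 9 (2E)-3-[(4S)-2,2-dimethyl-1,3-dioxolan-4-yl]-2-methylprop-2-enal
Conditions: Ph3P=C(CH3)CHO, CH2Cl2, 40 °C
Reagents that add atoms: 2-(triphenylphosphoranylidene)propanal, CC(C=O)=P(c1ccccc1)(c1ccccc1)c1ccccc1
Why: Wittig olefination with a stabilised formyl ylide gives the E trisubstituted enal (C4, C5 and its methyl); C7 comes unchanged from the chiral pool.

Step 8
Reactants: 9 (2E)-3-[(4S)-2,2-dimethyl-1,3-dioxolan-4-yl]-2-methylprop-2-enal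
Product: 10 (3S,4E)-5-[(4S)-2,2-dimethyl-1,3-dioxolan-4-yl]-4-methyl-1-(trimethylsilyl)pent-4-en-1-yn-3-ol
Conditions: ethynyltrimethylsilane, Me2Zn, ProPhenol ligand (cat., enantiomer that gives 3S), Ph3PO (cat.), toluene, 0 °C
Reagents that add atoms: ethynyltrimethylsilane, C#C[Si](C)(C)C
Why: Catalytic enantioselective zinc alkynylation of an α-substituted enal (1,2-addition); the dinuclear zinc–ligand complex sets C4 by reagent control, and the remote C7 centre should have little influence.

Step 9
Reactants: 10 (3S,4E)-5-[(4S)-2,2-dimethyl-1,3-dioxolan-4-yl]-4-methyl-1-(trimethylsilyl)pent-4-en-1-yn-3-ol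
Product: 12 (4S)-4-{(1E,3R)-3-[(4-methoxyphenyl)methoxy]-2-methylpent-1-en-4-yn-1-yl}-2,2-dimethyl-1,3-dioxolane, via silylalkyne PMB ether 11 (not isolated)
Conditions: NaH, 4-methoxybenzyl chloride, Bu4NI (cat.), THF/DMF, 0 °C to rt; then MeOH, K2CO3 (cat.), rt
Reagents that add atoms: 4-methoxybenzyl chloride, COc1ccc(CCl)cc1
Why: Williamson etherification protects O4 with a group that survives organolithium chemistry and is removed oxidatively; methanolysis of the C–Si bond in the same flask frees the terminal alkyne. The descriptor changes from 3S to 3R only through the priority change; the configuration is untouched.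

Step 10
Reactants: 12 (4S)-4-{(1E,3R)-3-[(4-methoxyphenyl)methoxy]-2-methylpent-1-en-4-yn-1-yl}-2,2-dimethyl-1,3-dioxolane
Product: 13 (4S)-4-{(1E,3R,4E)-5-iodo-3-[(4-methoxyphenyl)methoxy]-2-methylpenta-1,4-dien-1-yl}-2,2-dimethyl-1,3-dioxolane
Conditions: Cp2Zr(H)Cl, THF, rt; then I2, 0 °C
Reagents that add atoms: iodine, II
Why: Hydrozirconation adds Zr–H syn with zirconium at the terminal carbon, and iodinolysis with retention gives the E iodoalkene. It is done before the oxirane is present so that the hydride reagent meets no epoxide.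

Step 11
Reactants: 13 (4S)-4-{(1E,3R,4E)-5-iodo-3-[(4-methoxyphenyl)methoxy]-2-methylpenta-1,4-dien-1-yl}-2,2-dimethyl-1,3-dioxolane
Product: 14 (2S,3E,5R,6E)-7-iodo-5-[(4-methoxyphenyl)methoxy]-4-methylhepta-3,6-diene-1,2-diol
Conditions: AcOH/H2O/THF, 40 °C
Reagents that add atoms: none
Why: Mild acid hydrolysis of a terminal acetonide; the PMB ether and the iodoalkene are stable, and the electron-poor iodoalkene disfavours ionisation of the doubly allylic ether.

Step 12
Reactants: 14 (2S,3E,5R,6E)-7-iodo-5-[(4-methoxyphenyl)methoxy]-4-methylhepta-3,6-diene-1,2-diol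
Product: 15 (2S,3E,5R,6E)-7-iodo-5-[(4-methoxyphenyl)methoxy]-4-methyl-1-[(triethylsilyl)oxy]hepta-3,6-dien-2-ol
Conditions: TESCl, imidazole, CH2Cl2, −78 to −40 °C
Reagents that add atoms: chlorotriethylsilane, CC[Si](Cl)(CC)CC
Why: Selective silylation of the primary hydroxyl (O8) on steric grounds; it leaves the allylic C7 hydroxyl free to direct the epoxidation.

Step 13
Reactants: 15 (2S,3E,5R,6E)-7-iodo-5-[(4-methoxyphenyl)methoxy]-4-methyl-1-[(triethylsilyl)oxy]hepta-3,6-dien-2-ol
Product: 16 (1R)-1-{(2S,3S)-3-[(1R,2E)-3-iodo-1-[(4-methoxyphenyl)methoxy]prop-2-en-1-yl]-3-methyloxiran-2-yl}-2-[(triethylsilyl)oxy]ethan-1-ol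
Conditions: mCPBA, CH2Cl2, −20 to 0 °C
Reagents that add atoms: 3-chloroperoxybenzoic acid, OOC(=O)c1cccc(Cl)c1
Why: Hydroxyl-directed peracid epoxidation; the C5 methyl is cis to C7, so 1,3-allylic strain holds the C7–H bond in the olefin plane and the hydrogen-bonded peracid attacks the face syn to the hydroxyl. This should give the threo epoxy alcohol with C5 and C6 as in 26. The iodoalkene is too electron-poor to compete.

Step 14
Reactants: 16 (1R)-1-{(2S,3S)-3-[(1R,2E)-3-iodo-1-[(4-methoxyphenyl)methoxy]prop-2-en-1-yl]-3-methyloxiran-2-yl}-2-[(triethylsilyl)oxy]ethan-1-ol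
Product: 17 tert-butyl{(1R)-1-{(2S,3S)-3-[(1R,2E)-3-iodo-1-[(4-methoxyphenyl)methoxy]prop-2-en-1-yl]-3-methyloxiran-2-yl}-2-[(triethylsilyl)oxy]ethoxy}dimethylsilane (fragment B)
Conditions: TBSOTf, 2,6-lutidine, CH2Cl2, −78 °C
Reagents that add atoms: tert-butyldimethylsilyl trifluoromethanesulfonate, CC(C)(C)[Si](C)(C)OS(=O)(=O)C(F)(F)F
Why: Low-temperature silylation of the hindered secondary C7 hydroxyl with a hindered base leaves the oxirane and the primary TES ether intact and prevents Payne rearrangement in later basic steps.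

Step 15
Reactants: 17 fragment B (E-alkenyl iodide); 7 fragment A (tertiary pinacol boronate)
Product: 20 C8–C9 seco compound with Z-C2=C3 and Z-C9 iodide (O4 PMB; 5,6-oxirane; O7 TBS; O8 TES; O9' TBS), via alkenyllithium 18 (not isolated), via lithium boronate complex 19 (not isolated)
Conditions: 17, t-BuLi (2.0 equiv), Et2O, −78 °C; then 7, THF, −78 °C; then I2 (excess), THF/MeOH, −78 to 0 °C; then NaOMe, MeOH, 0 °C; aqueous Na2S2O3
Reagents that add atoms: iodine, II
Why: Zweifel olefination: iodine–lithium exchange on 17 gives the E-alkenyllithium 18 with retention of geometry, and 18 adds to the vacant orbital of the tertiary boronate 7 to give the tetracoordinate boronate 19. Iodine attacks the electron-rich alkenyl group of 19 and the tertiary carbon C1 shifts from boron to C2 anti to the new C3–I bond; methoxide then binds boron, and boron and iodide leave anti, which turns the E-alkenyl group into the Z olefin C2=C3. The closest known reaction type is the stereospecific olefination of secondary and tertiary pinacol boronic esters with alkenyllithium reagents. No ring is closed in this step. No stereocentre is created: C1, set in step 1, is carried over unchanged because 1,2-metallate shifts are retentive at the migrating carbon, and the only new stereo-element, the Z geometry, is fixed by the E geometry of 18 and the anti course of both migration and elimination. Boronate formation must outrun tin–lithium exchange; this is secured by pre-forming 18 with exactly two equivalents of t-BuLi (the second destroys t-BuI) and by the much higher Lewis acidity of boron compared with the hindered trisubstituted alkenylstannane. Only C1 can migrate, because it is the sole carbon ligand on boron apart from the alkenyl group. The excess iodine then cleaves the C9–Sn bond with retention, so the Z iodoalkene for ring closure is formed in the same operation; the oxirane, silyl ethers and PMB ether should not react with the alkenyllithium at −78 °C.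

Step 16
Reactants: 20 C8–C9 seco compound (O8 TES ether)
Product: 21 seco iodo-aldehyde (C8 aldehyde; otherwise as 20)
Conditions: (COCl)2, DMSO, CH2Cl2, −78 to −40 °C; then Et3N, −78 to 0 °C
Reagents that add atoms: none
Why: Swern conditions cleave a primary triethylsilyl ether in situ and oxidise it directly to the aldehyde, while the secondary and the allylic TBS ethers are untouched. Any O8 alcohol freed by methoxide in step 15 is oxidised to the same product.

Step 17
Reactants: 21 seco iodo-aldehyde
Product: 22 eleven-membered allylic alcohol (both C8 epimers; O4 PMB; O7 TBS; O9' TBS)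
Conditions: CrCl2 (excess), NiCl2 (cat.), DMSO/THF, rt, high dilution
Reagents that add atoms: none
Why: Nozaki–Hiyama–Kishi reaction; nickel inserts into the C9–I bond with retention of the Z geometry, and the alkenylchromium species formed by transmetalation adds to the C8 aldehyde to close the ring. The reagent is chemoselective for aldehydes and tolerates oxiranes, ethers and silyl ethers; the C8 configuration is irrelevant.

Step 18
Reactants: 22 eleven-membered allylic alcohol (C8 epimers)
Product: 23 eleven-membered epoxy enone (O4 PMB; O7 TBS; O9' TBS)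
Conditions: Dess–Martin periodinane, NaHCO3, CH2Cl2, 0 °C to rt
Reagents that add atoms: none
Why: Buffered hypervalent-iodine oxidation of both carbinol epimers gives the C8 ketone without enolising C7 or touching the oxirane.

Step 19
Reactants: 23 eleven-membered epoxy enone
Product: 24 C4 alcohol (O7 TBS; O9' TBS)
Conditions: DDQ, CH2Cl2/pH 7 phosphate buffer, 0 °C
Reagents that add atoms: none
Why: Oxidative cleavage of the 4-methoxybenzyl ether by hydride abstraction and hydrolysis, neutral and orthogonal to the silyl ethers. A transannular hemiketal with C8 cannot form because it would need a trans-fused oxirane in a six-membered ring.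

Step 20
Reactants: 24 C4 alcohol
Product: 25 C4 senecioate (O7 TBS; O9' TBS)
Conditions: 3-methylbut-2-enoyl chloride, pyridine, DMAP (cat.), CH2Cl2, 0 °C
Reagents that add atoms: 3-methylbut-2-enoyl chloride, CC(C)=CC(Cl)=O
Why: Acyl-transfer catalysed esterification of the only free hydroxyl; pyridine is used instead of a trialkylamine to limit ketene formation and deconjugation of the senecioyl group, and no alkoxide is formed that could trigger Payne rearrangement.

Step 21
Reactants: 25 C4 senecioate bis-silyl ether
Product: 26 target (CNP0163063.1)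
Conditions: HF·pyridine, pyridine, THF, 0 °C to rt
Reagents that add atoms: none
Why: Buffered fluoride removes both TBS ethers under weakly acidic, non-basic conditions, which avoids acyl migration, Payne rearrangement and enolisation of the α-ketol.

**Compound list**

1 | methyl (2E)-3,7-dimethylocta-2,6-dienoate (methyl geranate) | CC(C)=CCC/C(C)=C/C(=O)OC | starting material
2 | methyl (3R)-3,7-dimethyl-3-(4,4,5,5-tetramethyl-1,3,2-dioxaborolan-2-yl)oct-6-enoate | CC(C)=CCC[C@](CC(=O)OC)(C)B1OC(C)(C)C(C)(C)O1 | intermediate
3 | (3R)-3,7-dimethyl-3-(4,4,5,5-tetramethyl-1,3,2-dioxaborolan-2-yl)oct-6-enal | CC(C)=CCC[C@](CC=O)(C)B1OC(C)(C)C(C)(C)O1 | intermediate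
4 | 2-[(4R)-4,8-dimethylnon-7-en-1-yn-4-yl]-4,4,5,5-tetramethyl-1,3,2-dioxaborolane | CC(C)=CCC[C@](CC#C)(C)B1OC(C)(C)C(C)(C)O1 | intermediate
5 | (5R)-5,9-dimethyl-5-(4,4,5,5-tetramethyl-1,3,2-dioxaborolan-2-yl)dec-8-en-2-yn-1-ol | CC(C)=CCC[C@](CC#CCO)(C)B1OC(C)(C)C(C)(C)O1 | intermediate
6 | (2Z,5R)-5,9-dimethyl-5-(4,4,5,5-tetramethyl-1,3,2-dioxaborolan-2-yl)-2-(tributylstannyl)deca-2,8-dien-1-ol | CC(C)=CCC[C@](C/C=C(/CO)[Sn](CCCC)(CCCC)CCCC)(C)B1OC(C)(C)C(C)(C)O1 | intermediate
7 | tert-butyl{[(2Z,5R)-5,9-dimethyl-5-(4,4,5,5-tetramethyl-1,3,2-dioxaborolan-2-yl)-2-(tributylstannyl)deca-2,8-dien-1-yl]oxy}dimethylsilane (fragment A) | CC(C)=CCC[C@](C/C=C(/CO[Si](C)(C)C(C)(C)C)[Sn](CCCC)(CCCC)CCCC)(C)B1OC(C)(C)C(C)(C)O1 | intermediate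
8 | (4R)-2,2-dimethyl-1,3-dioxolane-4-carbaldehyde | O=C[C@@H]1OC(C)(C)OC1 | starting material
9 | (2E)-3-[(4S)-2,2-dimethyl-1,3-dioxolan-4-yl]-2-methylprop-2-enal | O=C/C(C)=C/[C@@H]1OC(C)(C)OC1 | intermediate
10 | (3S,4E)-5-[(4S)-2,2-dimethyl-1,3-dioxolan-4-yl]-4-methyl-1-(trimethylsilyl)pent-4-en-1-yn-3-ol | C[Si](C)(C)C#C[C@@H](O)/C(C)=C/[C@@H]1OC(C)(C)OC1 | intermediate
11 | {(3S,4E)-5-[(4S)-2,2-dimethyl-1,3-dioxolan-4-yl]-3-[(4-methoxyphenyl)methoxy]-4-methylpent-4-en-1-yn-1-yl}trimethylsilane | C[Si](C)(C)C#C[C@@H](OCc1ccc(OC)cc1)/C(C)=C/[C@@H]1OC(C)(C)OC1 | intermediate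
12 | (4S)-4-{(1E,3R)-3-[(4-methoxyphenyl)methoxy]-2-methylpent-1-en-4-yn-1-yl}-2,2-dimethyl-1,3-dioxolane | C#C[C@@H](OCc1ccc(OC)cc1)/C(C)=C/[C@@H]1OC(C)(C)OC1 | intermediate
13 | (4S)-4-{(1E,3R,4E)-5-iodo-3-[(4-methoxyphenyl)methoxy]-2-methylpenta-1,4-dien-1-yl}-2,2-dimethyl-1,3-dioxolane | I/C=C/[C@@H](OCc1ccc(OC)cc1)/C(C)=C/[C@@H]1OC(C)(C)OC1 | intermediate
14 | (2S,3E,5R,6E)-7-iodo-5-[(4-methoxyphenyl)methoxy]-4-methylhepta-3,6-diene-1,2-diol | I/C=C/[C@@H](OCc1ccc(OC)cc1)/C(C)=C/[C@H](O)CO | intermediate
15 | (2S,3E,5R,6E)-7-iodo-5-[(4-methoxyphenyl)methoxy]-4-methyl-1-[(triethylsilyl)oxy]hepta-3,6-dien-2-ol | I/C=C/[C@@H](OCc1ccc(OC)cc1)/C(C)=C/[C@H](O)CO[Si](CC)(CC)CC | intermediate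
16 | (1R)-1-{(2S,3S)-3-[(1R,2E)-3-iodo-1-[(4-methoxyphenyl)methoxy]prop-2-en-1-yl]-3-methyloxiran-2-yl}-2-[(triethylsilyl)oxy]ethan-1-ol | I/C=C/[C@@H](OCc1ccc(OC)cc1)[C@]1(C)O[C@H]1[C@H](O)CO[Si](CC)(CC)CC | intermediate
17 | tert-butyl{(1R)-1-{(2S,3S)-3-[(1R,2E)-3-iodo-1-[(4-methoxyphenyl)methoxy]prop-2-en-1-yl]-3-methyloxiran-2-yl}-2-[(triethylsilyl)oxy]ethoxy}dimethylsilane (fragment B) | I/C=C/[C@@H](OCc1ccc(OC)cc1)[C@]1(C)O[C@H]1[C@H](O[Si](C)(C)C(C)(C)C)CO[Si](CC)(CC)CC | intermediate
18 | E-alkenyllithium from 17 (lithium in place of iodine) | [Li]/C=C/[C@@H](OCc1ccc(OC)cc1)[C@]1(C)O[C@H]1[C@H](O[Si](C)(C)C(C)(C)C)CO[Si](CC)(CC)CC | intermediate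
19 | lithium boronate complex of 7 and 18 (boron bound to C1, to the E-alkenyl carbon C2 and to pinacol) | [Li+].CC(C)=CCC[C@](C/C=C(/CO[Si](C)(C)C(C)(C)C)[Sn](CCCC)(CCCC)CCCC)(C)[B-]1(/C=C/[C@@H](OCc2ccc(OC)cc2)[C@]2(C)O[C@H]2[C@H](O[Si](C)(C)C(C)(C)C)CO[Si](CC)(CC)CC)OC(C)(C)C(C)(C)O1 | intermediate
20 | C8–C9 seco compound: chain C9'–C9–C10–C11–C1–C2–C3–C4–C5–C6–C7–C8 with 2Z olefin, 9Z iodoalkene, O4 PMB ether, 5,6-oxirane, O7 TBS ether, O8 TES ether, O9' TBS ether; C1, C4, C5, C6, C7 as in 26 | CC(C)=CCC[C@](C/C=C(/CO[Si](C)(C)C(C)(C)C)I)(C)/C=C\[C@@H](OCc1ccc(OC)cc1)[C@]1(C)O[C@H]1[C@H](O[Si](C)(C)C(C)(C)C)CO[Si](CC)(CC)CC | intermediate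
21 | seco iodo-aldehyde: as 20 with C8 as aldehyde | CC(C)=CCC[C@](C/C=C(/CO[Si](C)(C)C(C)(C)C)I)(C)/C=C\[C@@H](OCc1ccc(OC)cc1)[C@]1(C)O[C@H]1[C@H](O[Si](C)(C)C(C)(C)C)C=O | intermediate
22 | eleven-membered allylic alcohol, both C8 epimers (O4 PMB, O7 TBS, O9' TBS; 2Z, 9Z; other centres as in 26) | CC(C)=CCC[C@]1(C)/C=C\[C@@H](OCc2ccc(OC)cc2)[C@]2(C)O[C@H]2[C@H](O[Si](C)(C)C(C)(C)C)C(O)/C(CO[Si](C)(C)C(C)(C)C)=C\C1 | intermediate
23 | eleven-membered epoxy enone (O4 PMB, O7 TBS, O9' TBS) | CC(C)=CCC[C@]1(C)/C=C\[C@@H](OCc2ccc(OC)cc2)[C@]2(C)O[C@H]2[C@H](O[Si](C)(C)C(C)(C)C)C(=O)/C(CO[Si](C)(C)C(C)(C)C)=C\C1 | intermediate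
24 | C4 alcohol of 23 (O7 TBS, O9' TBS) | CC(C)=CCC[C@]1(C)/C=C\[C@@H](O)[C@]2(C)O[C@H]2[C@H](O[Si](C)(C)C(C)(C)C)C(=O)/C(CO[Si](C)(C)C(C)(C)C)=C\C1 | intermediate
25 | C4 3-methylbut-2-enoate (O7 TBS, O9' TBS) | CC(C)=CCC[C@]1(C)/C=C\[C@@H](OC(=O)C=C(C)C)[C@]2(C)O[C@H]2[C@H](O[Si](C)(C)C(C)(C)C)C(=O)/C(CO[Si](C)(C)C(C)(C)C)=C\C1 | intermediate
26 | CNP0163063.1 | CC(C)=CCC[C@]1(C)/C=C\[C@@H](OC(=O)C=C(C)C)[C@]2(C)O[C@H]2[C@H](O)C(=O)/C(CO)=C\C1 | target

**Step count and risk**

Total steps: 21 (fragment A steps 1–6, fragment B steps 7–14, union and end game steps 15–21). Longest linear sequence: 15 steps (steps 7–21).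

Least certain steps:

Step 15 (key step). The most likely failure is tin–lithium exchange between 18 and the alkenylstannane of 7 competing with boronate formation at the hindered tertiary boron. The second risk is unselective consumption of iodine (premature iododestannylation, or iodomethoxylation of the 4-methylpent-3-enyl olefin) before the boronate complex has rearranged; both are fast processes of similar rate. The fallback takes tin out of the union and sets out from 5 and 17. Alcohol 5 is silylated (TMSCl, Et3N) to the trimethylsilyl ether F1. Alkenyllithium 18 is added to F1 and treated with one equivalent of iodine and then NaOMe/MeOH, which also removes the trimethylsilyl group and gives the enynol F2. Hydroxyl-directed trans-hydrostannation ([Cp*RuCl]4, Bu3SnH) gives the alkenylstannane F3, iodine gives the iodo alcohol F4, and TBSCl/imidazole returns to the route at 20.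

Step 17. Ring closure may be outrun by oligomerisation or by protodeiodination of the alkenyl metal species, because two cis olefins and the trans oxirane leave few strain-free conformations for the eleven-membered transition state; the α-silyloxy aldehyde may also epimerise while it waits. The fallback closes the same bond at the ketone oxidation level by palladium-catalysed acylation of the alkenylstannane, and sets out from 7 and 17. The union of step 15 is run with one equivalent of iodine at −78 °C so that the C–Sn bond survives, giving the stannane F5. Swern oxidation as in step 16 gives the aldehyde F6, NaClO2/NaH2PO4/2-methylbut-2-ene gives the acid F7, and 1-chloro-N,N,2-trimethylprop-1-en-1-amine gives the acid chloride F8. Intramolecular Stille acylation (Pd2(dba)3, P(2-furyl)3, toluene, high dilution, zerovalent palladium inserting into the C–Cl bond) returns to the route at 23.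

Step 13. Facial selectivity may be poor if the C4 ether oxygen or the neighbouring silyloxy group disturbs the 1,3-strain-controlled conformer, and the acid by-product may remove the triethylsilyl group. The fallback replaces substrate direction by reagent control and sets out from 15. Silylation (TBSOTf, 2,6-lutidine) gives the allylic silyl ether F9. Shi epoxidation with the fructose-derived ketone enantiomer that the spiro transition-state model assigns to the required face (KHSO5, buffered MeCN/H2O) returns to the route at 17.

Step 1. Enantiofacial discrimination may be insufficient because the two β-substituents, methyl and a primary alkyl chain, differ little in size. The fallback gives up catalyst control and sets out from 1. Borylation with an achiral CuCl/Xantphos catalyst gives the racemate, and preparative chromatography on a chiral stationary phase separates 2 from its enantiomer, the (3S)-boronate F10, returning to the route at 2.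

**Further compounds**

F1 | step 15 | trimethylsilyl ether of 5 | CC(C)=CCC[C@](CC#CCO[Si](C)(C)C)(C)B1OC(C)(C)C(C)(C)O1
F2 | step 15 | enynol: as 20 with C9≡C10 alkyne and free O9' hydroxyl | CC(C)=CCC[C@](CC#CCO)(C)/C=C\[C@@H](OCc1ccc(OC)cc1)[C@]1(C)O[C@H]1[C@H](O[Si](C)(C)C(C)(C)C)CO[Si](CC)(CC)CC
F3 | step 15 | alkenylstannane: as 20 with C9–SnBu3 and free O9' hydroxyl | CC(C)=CCC[C@](C/C=C(/CO)[Sn](CCCC)(CCCC)CCCC)(C)/C=C\[C@@H](OCc1ccc(OC)cc1)[C@]1(C)O[C@H]1[C@H](O[Si](C)(C)C(C)(C)C)CO[Si](CC)(CC)CC
F4 | step 15 | iodo alcohol: as 20 with free O9' hydroxyl | CC(C)=CCC[C@](C/C=C(/CO)I)(C)/C=C\[C@@H](OCc1ccc(OC)cc1)[C@]1(C)O[C@H]1[C@H](O[Si](C)(C)C(C)(C)C)CO[Si](CC)(CC)CC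
F5 | step 17 | stannane: as 20 with C9–SnBu3 in place of C9–I | CC(C)=CCC[C@](C/C=C(/CO[Si](C)(C)C(C)(C)C)[Sn](CCCC)(CCCC)CCCC)(C)/C=C\[C@@H](OCc1ccc(OC)cc1)[C@]1(C)O[C@H]1[C@H](O[Si](C)(C)C(C)(C)C)CO[Si](CC)(CC)CC
F6 | step 17 | stannyl aldehyde: as F5 with C8 as aldehyde | CC(C)=CCC[C@](C/C=C(/CO[Si](C)(C)C(C)(C)C)[Sn](CCCC)(CCCC)CCCC)(C)/C=C\[C@@H](OCc1ccc(OC)cc1)[C@]1(C)O[C@H]1[C@H](O[Si](C)(C)C(C)(C)C)C=O
F7 | step 17 | stannyl acid: as F5 with C8 as carboxylic acid | CC(C)=CCC[C@](C/C=C(/CO[Si](C)(C)C(C)(C)C)[Sn](CCCC)(CCCC)CCCC)(C)/C=C\[C@@H](OCc1ccc(OC)cc1)[C@]1(C)O[C@H]1[C@H](O[Si](C)(C)C(C)(C)C)C(O)=O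
F8 | step 17 | stannyl acid chloride: as F5 with C8 as acyl chloride | CC(C)=CCC[C@](C/C=C(/CO[Si](C)(C)C(C)(C)C)[Sn](CCCC)(CCCC)CCCC)(C)/C=C\[C@@H](OCc1ccc(OC)cc1)[C@]1(C)O[C@H]1[C@H](O[Si](C)(C)C(C)(C)C)C(Cl)=O
F9 | step 13 | O7 tert-butyldimethylsilyl ether of 15 | I/C=C/[C@@H](OCc1ccc(OC)cc1)/C(C)=C/[C@H](O[Si](C)(C)C(C)(C)C)CO[Si](CC)(CC)CC
F10 | step 1 | methyl (3S)-3,7-dimethyl-3-(4,4,5,5-tetramethyl-1,3,2-dioxaborolan-2-yl)oct-6-enoate (enantiomer of 2) | CC(C)=CCC[C@@](CC(=O)OC)(C)B1OC(C)(C)C(C)(C)O1
A1 | alternative 1 | seco iodo-aldehyde opened at C3–C4 (Z-iodoalkene on C1, C4 aldehyde, C8 ketone, O7 and O9' TBS ethers) | CC(C)=CCC[C@@](/C=C\I)(C)C/C=C(/CO[Si](C)(C)C(C)(C)C)C(=O)[C@@H](O[Si](C)(C)C(C)(C)C)[C@@H]1O[C@@]1(C)C=O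
A2 | alternative 2 | 1,2-dialkenylcycloheptenol with C3–C9 bond (C3 carbinol bearing the 2,6-dimethylhepta-1,5-dienyl group, C9 bearing vinyl and silyloxymethyl, cis C5=C6 in the ring; one diastereomer drawn) | CC(C)=CCC/C(C)=C/[C@@]1(O)[C@@H](OCc2ccc(OC)cc2)C(C)=C[C@H](O[Si](C)(C)C(C)(C)C)C(O[Si](C)(C)C(C)(C)C)[C@@]1(C=C)CO[Si](C)(C)C(C)(C)C
A3 | alternative 3 | secondary allylic acetate at C3 with E-C1=C2 (substrate of the Ireland–Claisen rearrangement; one C3 epimer drawn) | CC(C)=CCC/C(C)=C/[C@@H](OC(C)=O)[C@@H](OCc1ccc(OC)cc1)/C(C)=C/[C@@H]1OC(C)(C)OC1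
A4 | alternative 3 | rearranged acid with quaternary C1 and E-C2=C3 olefin | OC(=O)C[C@](C)(CCC=C(C)C)/C=C/[C@@H](OCc1ccc(OC)cc1)/C(C)=C/[C@@H]1OC(C)(C)OC1
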